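**Retrosynthetic overview**

- The target (20) is traced back to its 5,7-di-O-benzyl ether 19; the benzyl groups come off last by hydrogenolysis.
- Ring C is the only ring built, and it is closed last onto preformed ring A by cutting O1–C8a and C4–C4a together. This gives aryne 17 (from silyl triflate 11) and the enolate of formyl arylacetate 16, which already carries ring B on the future C3.
- The feature that allows this: C8a (bearing O1) and C4a (bearing the C4 carbonyl) are adjacent carbons of ring A, and the C5 oxygen flanks C4a, so an aryne across C4a–C8a can accept oxygen and acyl carbon in one operation with a defined orientation.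
- Triflate 11 comes from methyl 4-O-methylgallate 1 (benzylation, ester-to-phenol degradation, bromination, retro-Brook rearrangement, triflation); enol 16 comes from 3,4,5-trimethoxyphenylacetic acid 12 and methyl formate 14.

Key step: step 10

Remark: 16 is drawn as the hydrogen-bonded Z enol; its E enol and aldehyde tautomers are expected to equilibrate with it and to converge on the same enolate under the conditions of step 10.

**Route**

Step 1
Reactants: 1 methyl 3,5-dihydroxy-4-methoxybenzoate
Product: 2 methyl 3,5-bis(benzyloxy)-4-methoxybenzoate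
Conditions: BnBr (2.4 equiv), K2CO3, DMF, 60 °C
Reagents that add atoms: benzyl bromide, BrCc1ccccc1
Why: Williamson etherification of both phenols with benzyl bromide under carbonate base, which leaves the methyl ester and the methyl ether untouched.

Step 2
Reactants: 2 methyl 3,5-bis(benzyloxy)-4-methoxybenzoate
Product: 3 [3,5-bis(benzyloxy)-4-methoxyphenyl]methanol
Conditions: LiAlH4, THF, 0 °C to rt; Fieser work-up
Reagents that add atoms: none
Why: Hydride reduction of the benzoate ester to the benzylic alcohol with LiAlH4, to which the aryl ethers are inert.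

Step 3
Reactants: 3 [3,5-bis(benzyloxy)-4-methoxyphenyl]methanol
Product: 4 3,5-bis(benzyloxy)-4-methoxybenzaldehyde
Conditions: MnO2 (excess), CH2Cl2, rt
Reagents that add atoms: none
Why: Heterogeneous oxidation of an electron-rich benzylic alcohol with MnO2 should stop cleanly at the aldehyde.

Step 4
Reactants: 4 3,5-bis(benzyloxy)-4-methoxybenzaldehyde
Product: 6 3,5-bis(benzyloxy)-4-methoxyphenol, via aryl formate 5 (not isolated)
Conditions: mCPBA, CH2Cl2, 0 °C to rt; then K2CO3 (cat), MeOH, rt
Reagents that add atoms: meta-chloroperoxybenzoic acid, O=C(OO)c1cccc(Cl)c1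
Why: Baeyer–Villiger (Dakin-type) oxidation in which the electron-rich aryl group migrates in preference to hydride to give formate 5, which mild methanolysis converts into the symmetrical phenol 6.

Step 5
Reactants: 6 3,5-bis(benzyloxy)-4-methoxyphenol
Product: 7 3,5-bis(benzyloxy)-2-bromo-4-methoxyphenol
Conditions: NBS (1.0 equiv), CH2Cl2, −78 °C to 0 °C
Reagents that add atoms: N-bromosuccinimide, O=C1CCC(=O)N1Br
Why: Electrophilic aromatic bromination in which the two free ring positions are equivalent and each lies ortho to the hydroxyl and ortho or para to a benzyloxy group, so one equivalent of NBS at low temperature should give a single monobromide.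

Step 6
Reactants: 7 3,5-bis(benzyloxy)-2-bromo-4-methoxyphenol
Product: 8 [3,5-bis(benzyloxy)-2-bromo-4-methoxyphenoxy]trimethylsilane
Conditions: HMDS, THF, 70 °C; volatiles removed in vacuo, crude used directly
Reagents that add atoms: hexamethyldisilazane, C[Si](C)(C)N[Si](C)(C)C
Why: O-silylation of the phenol by HMDS gives ammonia as the only by-product, so the moisture-sensitive silyl ether can be carried on after simple evaporation.

Step 7
Reactants: 8 [3,5-bis(benzyloxy)-2-bromo-4-methoxyphenoxy]trimethylsilane
Product: 11 3,5-bis(benzyloxy)-4-methoxy-2-(trimethylsilyl)phenyl trifluoromethanesulfonate, via aryllithium 9 (not isolated), via lithium silylphenoxide 10 (not isolated)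
Conditions: n-BuLi (1.1 equiv), THF, −78 °C; then Tf2O (1.2 equiv), −78 °C to rt
Reagents that add atoms: trifluoromethanesulfonic anhydride, O=S(=O)(OS(=O)(=O)C(F)(F)F)C(F)(F)F
Why: Bromine–lithium exchange at −78 °C outpaces benzylic deprotonation, aryllithium 9 undergoes the 1,3 oxygen-to-carbon silyl shift (retro-Brook rearrangement) to phenoxide 10, and Tf2O traps the phenoxide as the triflate.

Step 8
Reactants: 12 3,4,5-trimethoxyphenylacetic acid
Product: 13 methyl 3,4,5-trimethoxyphenylacetate
Conditions: MeOH, H2SO4 (cat), reflux
Reagents that add atoms: methanol, CO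
Why: Fischer esterification driven to completion by the excess of methanol.

Step 9
Reactants: 13 methyl 3,4,5-trimethoxyphenylacetate; 14 methyl formate
Product: 16 methyl (Z)-3-hydroxy-2-(3,4,5-trimethoxyphenyl)acrylate, via sodium enolate 15 (not isolated)
Conditions: NaH (2 equiv), HCO2Me (excess), THF, 0 °C to rt; then 1 M HCl
Reagents that add atoms: none
Why: Crossed Claisen condensation (C-formylation) of the arylacetate enolate with the non-enolisable methyl formate, driven by formation of the stabilised enolate 15, which acid work-up converts into the enol.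

Step 10
Reactants: 11 3,5-bis(benzyloxy)-4-methoxy-2-(trimethylsilyl)phenyl trifluoromethanesulfonate; 16 methyl (Z)-3-hydroxy-2-(3,4,5-trimethoxyphenyl)acrylate
Product: 19 5,7-bis(benzyloxy)-6-methoxy-3-(3,4,5-trimethoxyphenyl)chromen-4-one, via aryne 17 (not isolated), via aryl caesium 18 (not isolated)
Conditions: CsF (4 equiv), THF, 65 °C; 11 added slowly to 16 (1.5 equiv)
Reagents that add atoms: none
Why: Proposed new method: fluoride attacks silicon of 11 and triflate departs, releasing aryne 17 across the carbons that become C4a and C8a, while CsF also converts enol 16 into its caesium enolate; the enolate oxygen adds at the aryne carbon remote from the flanking benzyloxy group (future C8a, forming O1–C8a), and the resulting aryl caesium 18, whose carbanion sits at future C4a, attacks the cis ester and expels methoxide (forming C4–C4a). The closest known reaction types are the CsF-mediated annulation of methyl salicylates with silylaryl triflates to xanthones, in which a phenoxide plays the part taken here by an enolate oxygen, and the aryne acyl-alkylation of beta-ketoesters, in which an aryne-derived aryl anion is captured by a neighbouring carbonyl group. Ring C is closed by a 6-exo-trig addition of the C4a carbanion to the ester carbonyl followed by elimination, and no stereocenter is formed. Two selectivities are needed, the sense of addition to the unsymmetrical aryne and O- versus C-attack of the ambident enolate. The first is secured by the benzyloxy group next to the aryne (future C5–O), which distorts and polarises the triple bond so that nucleophiles add at the remote carbon and the charge develops beside the inductively withdrawing oxygen, as is general for 3-alkoxyarynes. The second rests on the enolate carbon being fully substituted and shielded by the ester and the 3,4,5-trimethoxyphenyl group, whereas the formyl-derived oxygen is unhindered and carries most of the charge in a loosely paired caesium enolate, whose chelated Z geometry also holds the ester cis to the new aryl ether as ring closure requires.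

Step 11
Reactants: 19 5,7-bis(benzyloxy)-6-methoxy-3-(3,4,5-trimethoxyphenyl)chromen-4-one
Product: 20 5,7-dihydroxy-6-methoxy-3-(3,4,5-trimethoxyphenyl)chromen-4-one
Conditions: H2 (1 atm), 10% Pd/C, EtOAc/MeOH, rt
Reagents that add atoms: none
Why: Heterogeneous hydrogenolysis of the two aryl benzyl ethers over Pd/C, to which the methyl ethers are inert, with the reaction stopped at consumption of 19 to spare the C2–C3 double bond.

**Compound list**

1 | methyl 3,5-dihydroxy-4-methoxybenzoate | COC(=O)c1cc(O)c(OC)c(O)c1 | starting material
2 | methyl 3,5-bis(benzyloxy)-4-methoxybenzoate | COC(=O)c1cc(OCc2ccccc2)c(OC)c(OCc2ccccc2)c1 | intermediate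
3 | [3,5-bis(benzyloxy)-4-methoxyphenyl]methanol | OCc1cc(OCc2ccccc2)c(OC)c(OCc2ccccc2)c1 | intermediate
4 | 3,5-bis(benzyloxy)-4-methoxybenzaldehyde | O=Cc1cc(OCc2ccccc2)c(OC)c(OCc2ccccc2)c1 | intermediate
5 | 3,5-bis(benzyloxy)-4-methoxyphenyl formate | O=COc1cc(OCc2ccccc2)c(OC)c(OCc2ccccc2)c1 | intermediate
6 | 3,5-bis(benzyloxy)-4-methoxyphenol | Oc1cc(OCc2ccccc2)c(OC)c(OCc2ccccc2)c1 | intermediate
7 | 3,5-bis(benzyloxy)-2-bromo-4-methoxyphenol | Oc1cc(OCc2ccccc2)c(OC)c(OCc2ccccc2)c1Br | intermediate
8 | [3,5-bis(benzyloxy)-2-bromo-4-methoxyphenoxy]trimethylsilane | C[Si](C)(C)Oc1cc(OCc2ccccc2)c(OC)c(OCc2ccccc2)c1Br | intermediate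
9 | [2,4-bis(benzyloxy)-3-methoxy-6-(trimethylsilyloxy)phenyl]lithium | C[Si](C)(C)Oc1cc(OCc2ccccc2)c(OC)c(OCc2ccccc2)c1[Li] | intermediate
10 | lithium 3,5-bis(benzyloxy)-4-methoxy-2-(trimethylsilyl)phenoxide | [Li+].[O-]c1cc(OCc2ccccc2)c(OC)c(OCc2ccccc2)c1[Si](C)(C)C | intermediate
11 | 3,5-bis(benzyloxy)-4-methoxy-2-(trimethylsilyl)phenyl trifluoromethanesulfonate | C[Si](C)(C)c1c(OS(=O)(=O)C(F)(F)F)cc(OCc2ccccc2)c(OC)c1OCc1ccccc1 | intermediate
12 | 3,4,5-trimethoxyphenylacetic acid | OC(=O)Cc1cc(OC)c(OC)c(OC)c1 | starting material
13 | methyl 3,4,5-trimethoxyphenylacetate | COC(=O)Cc1cc(OC)c(OC)c(OC)c1 | intermediate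
14 | methyl formate | COC=O | starting material
15 | sodium (Z)-3-methoxy-3-oxo-2-(3,4,5-trimethoxyphenyl)prop-1-en-1-olate | COC(=O)/C(=C\[O-])c1cc(OC)c(OC)c(OC)c1.[Na+] | intermediate
16 | methyl (Z)-3-hydroxy-2-(3,4,5-trimethoxyphenyl)acrylate | COC(=O)/C(c1cc(OC)c(OC)c(OC)c1)=C\O | intermediate
17 | 3,5-bis(benzyloxy)-4-methoxybenzyne (1,2-didehydrobenzene) | C1#CC(OCc2ccccc2)=C(OC)C(OCc2ccccc2)=C1 | intermediate
18 | methyl (Z)-3-[3,5-bis(benzyloxy)-2-caesio-4-methoxyphenoxy]-2-(3,4,5-trimethoxyphenyl)acrylate | COC(=O)/C(=C\Oc1cc(OCc2ccccc2)c(OC)c(OCc2ccccc2)c1[Cs])c1cc(OC)c(OC)c(OC)c1 | intermediate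
19 | 5,7-bis(benzyloxy)-6-methoxy-3-(3,4,5-trimethoxyphenyl)chromen-4-one | COc1cc(-c2coc3cc(OCc4ccccc4)c(OC)c(OCc4ccccc4)c3c2=O)cc(OC)c1OC | intermediate
20 | 5,7-dihydroxy-6-methoxy-3-(3,4,5-trimethoxyphenyl)chromen-4-one | COc1cc(-c2coc3cc(O)c(OC)c(O)c3c2=O)cc(OC)c1OC | target

**Step count**

Total: 11 steps. Longest linear sequence: 9 steps (steps 1 to 7, then 10 and 11); the arylacetate branch (steps 8 and 9) joins at step 10.

**Steps most likely to fail**

1. Step 10 (proposed new method). Three processes could divert the annulation:
   - attack of the enolate through carbon, followed by transfer of the formyl group to the aryl anion (acyl-alkylation);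
   - O-arylation from an E-configured enolate, which cannot reach the ester;
   - protonation of aryl caesium 18 before acyl capture.

   The fallback closes the same ring C by the known deoxybenzoin route. It sets out from bromophenol 7 and acid 12 and rejoins the route at 19.
   - Phenol 7 is protected with chloromethyl methyl ether and iPr2NEt in CH2Cl2 to give 1,3-bis(benzyloxy)-4-bromo-2-methoxy-5-(methoxymethoxy)benzene F1.
   - Acid 12 is activated with 1,1'-carbonyldiimidazole and treated with N,O-dimethylhydroxylamine hydrochloride to give the Weinreb amide N-methoxy-N-methyl-2-(3,4,5-trimethoxyphenyl)acetamide F2.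
   - Bromine–lithium exchange on F1 (n-BuLi, THF, −78 °C) and addition of F2 should give 1-[2,4-bis(benzyloxy)-3-methoxy-6-(methoxymethoxy)phenyl]-2-(3,4,5-trimethoxyphenyl)ethanone F3.
   - HCl in MeOH removes the methoxymethyl group to give 1-[2,4-bis(benzyloxy)-6-hydroxy-3-methoxyphenyl]-2-(3,4,5-trimethoxyphenyl)ethanone F4.
   - Heating F4 with N,N-dimethylformamide dimethyl acetal in toluene at 90 °C supplies C2 as an enaminone, which the free phenol closes to 19 with loss of dimethylamine.

2. Step 5. The tetraoxygenated ring may take up a second bromine or be oxidised towards quinone-type material. The fallback avoids halogenation by using directed ortho-metalation. It sets out from phenol 6 and rejoins the route at 11, replacing steps 5 to 7.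
   - Phenol 6 is treated with isopropyl isocyanate and catalytic Et3N in CH2Cl2 to give 3,5-bis(benzyloxy)-4-methoxyphenyl propan-2-ylcarbamate F5.
   - In-situ N-silylation (TMSOTf, TMEDA, Et2O), ortho-lithiation between the carbamate and the benzyloxy group (n-BuLi, TMEDA, −78 °C) and a TMSCl quench with aqueous work-up should give 3,5-bis(benzyloxy)-4-methoxy-2-(trimethylsilyl)phenyl propan-2-ylcarbamate F6.
   - DBU and Et2NH in MeCN at 40 °C cleave the carbamate, and PhNTf2 added to the same flask converts the phenoxide into 11.

3. Step 11. Hydrogenation may continue into the C2–C3 double bond of the pyranone, or the hindered 5-O-benzyl ether may cleave slowly. The fallback replaces reduction by Lewis-acid ether cleavage. It sets out from 19 and arrives directly at 20: BCl3 with pentamethylbenzene as benzyl-cation scavenger in CH2Cl2 at −78 °C should remove both benzyl groups without hydrogen and without touching the methyl ethers at that temperature. No new compound arises on the way (F0).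

**Further compounds**

F1 | step 10 | 1,3-bis(benzyloxy)-4-bromo-2-methoxy-5-(methoxymethoxy)benzene | COCOc1cc(OCc2ccccc2)c(OC)c(OCc2ccccc2)c1Br
F2 | step 10 | N-methoxy-N-methyl-2-(3,4,5-trimethoxyphenyl)acetamide | CON(C)C(=O)Cc1cc(OC)c(OC)c(OC)c1
F3 | step 10 | 1-[2,4-bis(benzyloxy)-3-methoxy-6-(methoxymethoxy)phenyl]-2-(3,4,5-trimethoxyphenyl)ethanone | COCOc1cc(OCc2ccccc2)c(OC)c(OCc2ccccc2)c1C(=O)Cc1cc(OC)c(OC)c(OC)c1
F4 | step 10 | 1-[2,4-bis(benzyloxy)-6-hydroxy-3-methoxyphenyl]-2-(3,4,5-trimethoxyphenyl)ethanone | Oc1cc(OCc2ccccc2)c(OC)c(OCc2ccccc2)c1C(=O)Cc1cc(OC)c(OC)c(OC)c1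
F5 | step 5 | 3,5-bis(benzyloxy)-4-methoxyphenyl propan-2-ylcarbamate | CC(C)NC(=O)Oc1cc(OCc2ccccc2)c(OC)c(OCc2ccccc2)c1
F6 | step 5 | 3,5-bis(benzyloxy)-4-methoxy-2-(trimethylsilyl)phenyl propan-2-ylcarbamate | CC(C)NC(=O)Oc1cc(OCc2ccccc2)c(OC)c(OCc2ccccc2)c1[Si](C)(C)C
F0 | step 11 | none | none
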